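**Retrosynthetic overview**
1. Ring B comes from 3-bromophenol (1): OH-directed dibromination gives 2,4,5-tribromophenol (2), which already carries all three ring-B bromines.
2. Key disconnection: the diaryl ether C–O bond at C6 of 2, its only free ortho C–H. This C–H is oxidised with iodosylbenzene (3) to an iodonium ylide, whose rhodium carbenoid inserts into the O–H of ring A, bought as 5-bromo-2-methoxyphenol (4). The sequence runs through ylide 5 to methyl ether 6.
3. Last disconnection: the O–CH3 bond of 6, cleaved to give target 7.
4. No ring is formed; both benzene rings are bought and all four bromines are in place before the coupling.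

Assumption: the target has no stereocentre or other stereogenic element, so it is one achiral compound and no enantiocontrol is needed.

**Route**

Step 1
Reactants: 1 3-bromophenol
Product: 2 2,4,5-tribromophenol
Conditions: Br2 (2.05 equiv), AcOH, 15 °C → rt; NaHSO3 work-up, recrystallise
Reagents that add atoms: bromine, BrBr
Why: Electrophilic aromatic bromination (SEAr): the OH group directs to its para position (C4) and its less hindered ortho position (C6), while C2, wedged between OH and Br, reacts last, so two equivalents stop at the 2,4,5-pattern.

Step 2
Reactants: 2 2,4,5-tribromophenol; 3 iodosylbenzene; 4 5-bromo-2-methoxyphenol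
Product: 6 3,4,6-tribromo-2-(5-bromo-2-methoxyphenoxy)phenol, via iodonium ylide 5 (not isolated)
Conditions: 3 (1.05 equiv), 4 Å MS, CH2Cl2, 0 °C → rt, dark; then 4 (1.5 equiv), Rh2(esp)2 (1 mol %), rt
Reagents that add atoms: none
Why: Proposed new method: a formal ortho C–H aryloxylation of a phenol in which the acidic, electron-poor phenol 2 exchanges onto I(III) and, being too electron-poor for phenoxenium-type dearomatisation, shifts iodine to its only free ortho carbon with loss of water to give zwitterion 5; Rh(II) then expels PhI to give a rhodium-bound o-quinoid carbene that is attacked by the OH oxygen of 4, and proton transfer with re-aromatisation gives 6 with the C–O bond fixed at the carbon that carried iodine. The closest known reaction types are base-mediated formation of 2-(phenyliodonio)phenolates from acceptor-substituted phenols, Rh(II)/Cu-catalysed X–H insertion of 1,3-dicarbonyl iodonium ylides (including ylides generated in situ from PhIO), and carbene transfer from o-quinone diazides.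

Step 3
Reactants: 6 3,4,6-tribromo-2-(5-bromo-2-methoxyphenoxy)phenol
Product: 7 3,4,6-tribromo-2-(5-bromo-2-hydroxyphenoxy)phenol
Conditions: BBr3 (3 equiv), CH2Cl2, −78 °C → rt; H2O quench at 0 °C, no base in work-up
Reagents that add atoms: none
Why: Lewis-acid ether cleavage (BBr3 demethylation): boron binds the methoxy oxygen and bromide attacks the methyl carbon by SN2, leaving the diaryl ether and the four aryl–Br bonds untouched.

**Compound list**
1 | 3-bromophenol | Oc1cccc(Br)c1 | starting material
2 | 2,4,5-tribromophenol | Oc1cc(Br)c(Br)cc1Br | intermediate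
3 | iodosylbenzene | O=Ic1ccccc1 | starting material
4 | 5-bromo-2-methoxyphenol | COc1ccc(Br)cc1O | starting material
5 | 3,4,6-tribromo-2-(phenyliodonio)phenolate (iodonium ylide, zwitterion) | [O-]c1c(Br)cc(Br)c(Br)c1[I+]c1ccccc1 | intermediate
6 | 3,4,6-tribromo-2-(5-bromo-2-methoxyphenoxy)phenol | COc1ccc(Br)cc1Oc1c(O)c(Br)cc(Br)c1Br | intermediate
7 | 3,4,6-tribromo-2-(5-bromo-2-hydroxyphenoxy)phenol | Oc1ccc(Br)cc1Oc1c(O)c(Br)cc(Br)c1Br | target

**Step count and risks**
Total step count: 3. Longest linear sequence: 3 steps (1 → 2 → 6 → 7).

The three steps most likely to fail, most risky first: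

Step 2 (the proposed new step). Three things can go wrong:
- PhIO may oxidise 2 at the bromine-bearing para carbon instead of forming the C–I(III) bond.
- The carbenoid may be captured by the phenolate oxygen of a second ylide or by unreacted 2.
- The carbenoid may attack a ring carbon of 4 instead of its O–H.

The fallback uses known chemistry only; it sets out from 4 and comes back to the route at 6. SNAr of the potassium salt of 4 on commercial 3-bromo-2-fluorobenzaldehyde (O=Cc1cccc(Br)c1F; K2CO3, DMF, 90 °C) gives 3-bromo-2-(5-bromo-2-methoxyphenoxy)benzaldehyde F2. Baeyer–Villiger oxidation (mCPBA, CH2Cl2, rt) gives 3-bromo-2-(5-bromo-2-methoxyphenoxy)phenyl formate F3. Methanolysis (cat. K2CO3, MeOH, rt) completes the Dakin sequence to 3-bromo-2-(5-bromo-2-methoxyphenoxy)phenol F4. The free-phenol ring is then brominated para and ortho to its OH (Br2, 2.0 equiv, CH2Cl2, 0 °C), which gives 6; the bromoanisole ring is expected to react more slowly.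

Step 1. The risk is over-bromination to 2,3,4,6-tetrabromophenol and some 2,3,4-isomer that is hard to remove. The fallback replaces the one-pot, substrate-controlled double substitution by two reagent-controlled stages with a purifiable intermediate; it sets out from 1 and comes back at 2. Tetrabutylammonium tribromide (1.0 equiv, CH2Cl2–MeOH, rt) brominates 1 only para to OH to give 3,4-dibromophenol F1, which is purified. Amine-directed ortho-bromination (NBS 1.0 equiv, i-Pr2NH 10 mol %, CH2Cl2, 0 °C) then delivers bromine to the less hindered ortho carbon C6 and gives 2.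

Step 3. The risk is acid-mediated bromine migration or loss on the activated phenol rings under BBr3/HBr, or incomplete cleavage. The fallback removes the ether cleavage altogether by carrying the ring-A hydroxyl as a formyl group; it sets out from 2 and comes back at 7. Compound 2 is converted into ylide 5 as in step 2 and coupled under the same Rh conditions with commercial 4-bromo-2-hydroxybenzaldehyde (O=Cc1ccc(Br)cc1O) in place of 4, which gives 4-bromo-2-(2,3,5-tribromo-6-hydroxyphenoxy)benzaldehyde F5. Baeyer–Villiger oxidation (mCPBA, CH2Cl2, rt) gives 4-bromo-2-(2,3,5-tribromo-6-hydroxyphenoxy)phenyl formate F6. Acidic methanolysis (HCl, MeOH, rt) gives 7; base is avoided so that the ring-A phenoxide cannot close onto the neighbouring C–Br to form a dibenzodioxin.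

**Further compounds**
F1 | step 1 | 3,4-dibromophenol | Oc1ccc(Br)c(Br)c1
F2 | step 2 | 3-bromo-2-(5-bromo-2-methoxyphenoxy)benzaldehyde | COc1ccc(Br)cc1Oc1c(Br)cccc1C=O
F3 | step 2 | 3-bromo-2-(5-bromo-2-methoxyphenoxy)phenyl formate | COc1ccc(Br)cc1Oc1c(Br)cccc1OC=O
F4 | step 2 | 3-bromo-2-(5-bromo-2-methoxyphenoxy)phenol | COc1ccc(Br)cc1Oc1c(Br)cccc1O
F5 | step 3 | 4-bromo-2-(2,3,5-tribromo-6-hydroxyphenoxy)benzaldehyde | O=Cc1ccc(Br)cc1Oc1c(O)c(Br)cc(Br)c1Br
F6 | step 3 | 4-bromo-2-(2,3,5-tribromo-6-hydroxyphenoxy)phenyl formate | O=COc1ccc(Br)cc1Oc1c(O)c(Br)cc(Br)c1Br
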